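Percent of the J charged is my unit, because in it D and J of the autumn run can be added: at 15.0 h they sum to 98.5%, and I book the gap as L.

in all of them: J 1.5 M; X 200 mM (held)

| flask | E | remark | time |
|---|---|---|---|
| autumn | 0.060 M | run made earlier |  |
| flask | 0.0300 M |  | 3.0 d |

- autumn (time / h: D / %, J / %): 1.00: 0.8, 99.8; 2.00: 1.8, 98.5; 4.00: 6.8, 93.2; 8.00: 14.0, 85.9; 15.0: 20.0, 78.5

(scatter of a reading: 0.5 percentage points)

- percent here means J units held: one L counts as two
- at the start none of Z is dissolved
- candidate steps: X <-> Z; J + Z <-> D; 2 J -> L; Z + E -> G
- no earlier run changes the charge of E; that part of a forecast is a guess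

- south-east: doubling the saturation concentration of X, all else as stated
- south-west: doubling the transfer coefficient of X, all else as stated

1. the D standing at 3.0 d, as a percentage of the J charged
2. concentration of Z in solution at 8.0 h, in percent of saturation
3. the change that raises the amount of D at 3.0 d, in percent of the J charged most ("none" if none brings more than 2 percentage points) (south-east / south-west / none)
4. amount of D at 3.0 d, in percent of the J charged, after south-west

The concentration that sets the order of the rate is cZ: while X holds Z near its saturation of 200 mM, J + Z <-> D is pseudo-first-order in J, so D should relax to a plateau. I reach that plateau by two ways. The first uses the fall of the slope, in fractions of the charge per hour, over the last two intervals of the autumn run: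

first slope = 0.0180 /h, second slope = 0.00857 /h

relaxation time = 7.00 h

plateau of D = 23.0%

The second way takes the readings a, b, c at the equal spacing of 1.00 h, 8.00 h and 15.0 h:

plateau of D = (a·c − b·b)/(a + c − b − b) = 25.0%

The two part by 2 percentage points, and the second is the one that cheats: its reading a grew at 0.00800 /h, slower than the 0.0250 /h between 2.00 h and 4.00 h, so it stands in the lag, on another curve.

I therefore keep 23.0%, and with J falling as D rises this gives the standing ratio ρ, cD/cJ on the plateau at fixed cZ, 0.305. It holds neither cE nor the transfer coefficient, and the relaxation time is shorter than 3.0 d, so for the flask, with half the E, I expect 23.0%, no gain from south-west, and 37.9% from south-east, before L.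

The forecast gives 23.2% (20.5% to 26%), Z at 55% (44% to 66%), south-east as best, and 23.2% (20.5% to 26%) after south-west, holding that “the E charge and the transfer coefficient hardly matter”; its plateau ratio is 0.32, mine 0.305.

The flask gives 23.7%, Z at 79.4%, higher than forecast by 24 points, south-east as best with 15 points against 0 points, and 23.7% after south-west.

    X ⇌ Z, rate k1*(csat - [Z]) (kL = 0.603 /h)
    J + Z ⇌ D (K = 1.60 /M, k = 0.266 /M/h)
    2 J → L (k = 1.92 × 10⁻⁴ /M/h)
    Z + E → G (k = 34.5 /M/h)

The neighbouring flask charges 2.5 M of J, and at 3.0 d its Z stands at 0.200 M, so I carry the ratio over unchanged. With L at 4.19%, ρ = 0.305 splits what remains: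

D = ρ/(1 + ρ) · (whole − L) = 22.4%

In the neighbouring flask J stands at 72.5%, and D stands at 23.3%.

(The readings are calculated for an exercise; noise was put on by code.)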